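A direct plan would esterify ferulic acid and then caffeic acid onto butane-1,3-diol (whichever enantiomer delivers the cyclobutane configuration of A3; monoester A1, mixed diester A2), irradiate A2 to the macrocyclic β-truxinate A3, reduce it to the cyclobutane diol A4 and open the C7–C7' bond by oxidising the catechol. Its weakest steps would be:
(a) the two tether esterifications, which would spend two steps on unprotected phenols for a linker that is cut off again;
(b) the photocycloaddition, where the absolute sense of every ring centre would rest on one remote methyl group and one folded conformer, against E/Z isomerisation;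
(c) the oxidative ring opening on the last intermediate, which would erase C7 and C7' and rebuild C7' by uncatalysed addition of water to a quinone methide, with nothing to fix its configuration.

Plan of the new route. C7'–OH is taken back to the aryl ketone. The 4-aroyl-2-aryloxolane is then cut at C7–C8 and C8'–C9' in one retro Prins–pinacol step, giving the acetal of vanillin acetate with an (R)-2-aryl-pent-3-ene-1,2-diol. The diol is cut at C7'–C8' (alkynylation of an aryl glyoxylate) and at ring B–C7' (aryl Grignard plus oxalate).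
Enabling feature: the ring atoms O1–C9'H2–C8', with the oxygenated carbon C7' on C8', are a 1,2-diol in which C9' has slipped from C7' to C8', and C7 is an aldehyde carbon on O1.
The oxolane is the only core ring and forms once, in step 6, from an open-chain precursor, so no cyclobutane, tether or quinone methide occurs. C7' is reset by a reduction in which catalyst and substrate are matched.

Key step: step 6

Assumptions: lignan numbering is used (C7–C9 on the ring A side, C7'–C9' on the ring B side; ring A = guaiacyl, ring B = catechol); Ts = 4-methylbenzenesulfonyl, TBDPS = tert-butyl(diphenyl)silyl; 1, 3, 6 and 9 are commercial. In step 6 the chair with the ring B aryl group equatorial is taken as the reactive one; if the other chair dominated, the antipodal ligand would be used in step 3.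

Step 1
Reactants: 1 4-bromobenzene-1,2-diol
Product: 2 4-bromo-1,2-phenylene bis(4-methylbenzenesulfonate)
Conditions: TsCl (2.3 equiv), Et3N (3 equiv), DMAP (5 mol%), CH2Cl2, 0 °C to rt
Reagents that add atoms: 4-methylbenzenesulfonyl chloride, Cc1ccc(cc1)S(Cl)(=O)=O
Why: O-sulfonylation of both phenols masks the catechol as an electron-poor bis(arenesulfonate) that should survive organomagnesium, hydride and Lewis acid and will later keep the benzylic carbon C7' from ionising.

Step 2
Reactants: 2 4-bromo-1,2-phenylene bis(4-methylbenzenesulfonate); 3 diethyl oxalate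
Product: 5 ethyl 2-[3,4-bis(TsO)phenyl]-2-oxoacetate, via arylmagnesium chloride 4 (not isolated)
Conditions: i-PrMgCl·LiCl (1.05 equiv), THF, −20 °C; then addition to 3 (2.5 equiv), THF, −78 °C; aq NH4Cl
Reagents that add atoms: none
Why: Bromine–magnesium exchange (the sulfonyloxy groups are meta and para to bromine, so no aryne can form) and acylation of the arylmagnesium with excess oxalate, whose magnesium hemiketal alkoxide holds the adduct until work-up, should give the aryl glyoxylate that carries ring B, C7' and the future C9'.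

Step 3
Reactants: 5 ethyl 2-[3,4-bis(TsO)phenyl]-2-oxoacetate; 6 tert-butyl(diphenyl)(prop-2-yn-1-yloxy)silane
Product: 7 ethyl (2S)-2-[3,4-bis(TsO)phenyl]-2-hydroxy-5-(TBDPS-oxy)pent-3-ynoate
Conditions: Zn(OTf)2 (20 mol%), (1S,2S)- or (1R,2R)-2-(dimethylamino)-1-(4-nitrophenyl)-3-[(tert-butyldimethylsilyl)oxy]propan-1-ol (22 mol%, the antipode that gives 7), Et3N (30 mol%), toluene, 70 °C
Reagents that add atoms: none
Why: Catalytic enantioselective alkynylation of an α-keto ester, in which the zinc alkynylide made from 6 adds to the ketone carbonyl held by the chiral zinc amino alkoxide, joins C7' to C8' and sets the tertiary carbinol C7' as the only stereocentre put in by a reagent before the key step.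

Step 4
Reactants: 7 ethyl (2S)-2-[3,4-bis(TsO)phenyl]-2-hydroxy-5-(TBDPS-oxy)pent-3-ynoate
Product: 8 (2R,3E)-2-[3,4-bis(TsO)phenyl]-5-(TBDPS-oxy)pent-3-ene-1,2-diol
Conditions: LiAlH4 (3 equiv), THF, 0 °C to rt; aq Rochelle salt
Reagents that add atoms: none
Why: LiAlH4 reduces the ester to the primary alcohol C9', and the tertiary alkoxide then directs trans-hydroalumination of the alkyne through a five-membered alkenylalanate, so only the E-alkene should form while the stereocentre is untouched (its descriptor changes to R by priority only).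

Step 5
Reactants: 8 (2R,3E)-2-[3,4-bis(TsO)phenyl]-5-(TBDPS-oxy)pent-3-ene-1,2-diol; 9 4-formyl-2-methoxyphenyl acetate
Product: 10 4-{(4R)-4-[3,4-bis(TsO)phenyl]-4-[(1E)-3-(TBDPS-oxy)prop-1-en-1-yl]-1,3-dioxolan-2-yl}-2-methoxyphenyl acetate (both epimers at the acetal carbon)
Conditions: 9 (1.2 equiv), TsOH·H2O (5 mol%), MgSO4, CH2Cl2, rt
Reagents that add atoms: none
Why: Acid-catalysed acetalisation of the 1,2-diol should give the five-membered dioxolane (the E-alkene rules out a seven-membered acetal), and both epimers at the acetal carbon are usable because that carbon becomes planar in step 6.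

Step 6
Reactants: 10 4-{(4R)-4-[3,4-bis(TsO)phenyl]-4-[(1E)-3-(TBDPS-oxy)prop-1-en-1-yl]-1,3-dioxolan-2-yl}-2-methoxyphenyl acetate
Product: 12 4-[(2S,3R,4S)-4-[3,4-bis(TsO)benzoyl]-3-(TBDPS-oxymethyl)oxolan-2-yl]-2-methoxyphenyl acetate, via oxocarbenium tin alkoxide 11 (not isolated)
Conditions: SnCl4 (1.5 equiv), CH2Cl2, −78 to −30 °C; aq NaHCO3; then DBU (0.1 equiv), CH2Cl2, rt
Reagents that add atoms: none
Why: Pinacol-terminated Prins cyclisation: SnCl4 opens the acetal at the tertiary oxygen to the E-oxocarbenium ion 11, C8 of the alkene attacks C7 through a chair transition state, and the positive charge building up at C8' is quenched by a 1,2-shift of C9' from C7' to C8' as the tin alkoxide collapses to the aryl ketone (the same product results if the order is 2-oxonia-Cope rearrangement, then aldol closure of the tin enolate onto the CH2=O+ end). The closest known reaction type is the Lewis acid rearrangement of 4-alkenyl-1,3-dioxolanes (acetals of allylic 1,2-diols) to 3-acyl-tetrahydrofurans. The oxolane is closed by a 6-endo cation–olefin cyclisation to an oxan-4-yl cation followed by ring contraction (or, in the alternative order, by a 5-exo aldol addition). C7 and C8 are set together: the E-oxocarbenium ion and the E-alkene put ring A and CH2OSi equatorial, hence 7,8-trans, and the (R)-configured C7' with its aryl group equatorial (the chair that avoids a syn-axial aryl/H8 contact and leads to the Z-enolate) fixes the alkene face that gives 7S,8R. C8' is formed trans to C9 because the C8–C9 bond is antiperiplanar to C8'–C7' in that chair, and as it is α to the ketone the DBU treatment should funnel any epimer to the all-trans oxolane. The step needs C–C bond formation to outrun ionisation of the tertiary benzylic C7'–O bond and aryl migration; the two sulfonyloxy groups on ring B suppress both, and the acetoxy group on ring A keeps the oxocarbenium ion electrophilic and the new C7–O bond inert to the Lewis acid.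

Step 7
Reactants: 12 4-[(2S,3R,4S)-4-[3,4-bis(TsO)benzoyl]-3-(TBDPS-oxymethyl)oxolan-2-yl]-2-methoxyphenyl acetate
Product: 13 4-[(2S,3R,4S)-4-{(R)-[3,4-bis(TsO)phenyl](hydroxy)methyl}-3-(TBDPS-oxymethyl)oxolan-2-yl]-2-methoxyphenyl acetate
Conditions: 2-methyl-CBS-oxazaborolidine (0.2 equiv, matched enantiomer, chosen for the (R)-carbinol), BH3·SMe2 (0.8 equiv), THF, −20 °C; MeOH quench
Reagents that add atoms: none
Why: Corey–Bakshi–Shibata reduction, in which the oxazaborolidine delivers hydride to the ketone face that gives the (R)-carbinol C7' (aryl as the large group), the same face the substrate prefers by the Felkin–Anh model with C8 as the large α-substituent, so catalyst and substrate are matched and any enantiomeric ketone should react slowly and end mainly as a separable diastereomer.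

Step 8
Reactants: 13 4-[(2S,3R,4S)-4-{(R)-[3,4-bis(TsO)phenyl](hydroxy)methyl}-3-(TBDPS-oxymethyl)oxolan-2-yl]-2-methoxyphenyl acetate
Product: 14 4-[(R)-{(3S,4R,5S)-4-(TBDPS-oxymethyl)-5-(4-hydroxy-3-methoxyphenyl)oxolan-3-yl}(hydroxy)methyl]benzene-1,2-diol
Conditions: Mg turnings (15 equiv), MeOH, rt, ultrasound; aq NH4Cl
Reagents that add atoms: none
Why: Electron transfer from Mg in MeOH cleaves the S–O bond of both aryl sulfonates (reductive desulfonylation) and the Mg(OMe)2 formed transesterifies the aryl acetate, whereas the alkyl silyl ether, the benzylic alcohol and the benzylic ether should not be reduced.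

Step 9
Reactants: 14 4-[(R)-{(3S,4R,5S)-4-(TBDPS-oxymethyl)-5-(4-hydroxy-3-methoxyphenyl)oxolan-3-yl}(hydroxy)methyl]benzene-1,2-diol
Product: 15 4-[(R)-hydroxy{(3S,4R,5S)-5-(4-hydroxy-3-methoxyphenyl)-4-(hydroxymethyl)oxolan-3-yl}methyl]benzene-1,2-diol
Conditions: TBAF (1.5 equiv), AcOH (1.5 equiv), THF, 0 °C to rt
Reagents that add atoms: none
Why: Fluoride-induced cleavage of the primary silyl ether, buffered with acetic acid so that the catechol and the two para-hydroxybenzylic C–O bonds meet neither strong base nor acid, should release the C9 hydroxyl and give the target with all four stereocentres unchanged.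

Compound list
1 | 4-bromobenzene-1,2-diol (4-bromocatechol) | Oc1ccc(Br)cc1O | starting material
2 | 4-bromo-1,2-phenylene bis(4-methylbenzenesulfonate) | Cc1ccc(cc1)S(=O)(=O)Oc1ccc(Br)cc1OS(=O)(=O)c1ccc(C)cc1 | intermediate
3 | diethyl oxalate | CCOC(=O)C(=O)OCC | starting material
4 | [3,4-bis(4-methylbenzenesulfonyloxy)phenyl]magnesium chloride (LiCl complex) | Cc1ccc(cc1)S(=O)(=O)Oc1ccc([Mg]Cl)cc1OS(=O)(=O)c1ccc(C)cc1 | intermediate
5 | ethyl 2-[3,4-bis(4-methylbenzenesulfonyloxy)phenyl]-2-oxoacetate | CCOC(=O)C(=O)c1ccc(OS(=O)(=O)c2ccc(C)cc2)c(OS(=O)(=O)c2ccc(C)cc2)c1 | intermediate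
6 | tert-butyl(diphenyl)(prop-2-yn-1-yloxy)silane | C#CCO[Si](c1ccccc1)(c1ccccc1)C(C)(C)C | starting material
7 | ethyl (2S)-2-[3,4-bis(4-methylbenzenesulfonyloxy)phenyl]-5-{[tert-butyl(diphenyl)silyl]oxy}-2-hydroxypent-3-ynoate | CCOC(=O)[C@](O)(c1ccc(OS(=O)(=O)c2ccc(C)cc2)c(OS(=O)(=O)c2ccc(C)cc2)c1)C#CCO[Si](c1ccccc1)(c1ccccc1)C(C)(C)C | intermediate
8 | (2R,3E)-2-[3,4-bis(4-methylbenzenesulfonyloxy)phenyl]-5-{[tert-butyl(diphenyl)silyl]oxy}pent-3-ene-1,2-diol | OC[C@](O)(c1ccc(OS(=O)(=O)c2ccc(C)cc2)c(OS(=O)(=O)c2ccc(C)cc2)c1)/C=C/CO[Si](c1ccccc1)(c1ccccc1)C(C)(C)C | intermediate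
9 | 4-formyl-2-methoxyphenyl acetate (vanillin acetate) | COc1cc(C=O)ccc1OC(C)=O | starting material
10 | 4-{(4R)-4-[3,4-bis(4-methylbenzenesulfonyloxy)phenyl]-4-[(1E)-3-{[tert-butyl(diphenyl)silyl]oxy}prop-1-en-1-yl]-1,3-dioxolan-2-yl}-2-methoxyphenyl acetate (both epimers at C2 of the dioxolane) | COc1cc(C2OC[C@](O2)(c2ccc(OS(=O)(=O)c3ccc(C)cc3)c(OS(=O)(=O)c3ccc(C)cc3)c2)/C=C/CO[Si](c2ccccc2)(c2ccccc2)C(C)(C)C)ccc1OC(C)=O | intermediate
11 | ring-opened E-oxocarbenium ion of 10 with the tertiary oxygen bound to tin (zwitterion, C7' still R) | COc1cc(/C=[O+]/C[C@](O[Sn-](Cl)(Cl)(Cl)Cl)(c2ccc(OS(=O)(=O)c3ccc(C)cc3)c(OS(=O)(=O)c3ccc(C)cc3)c2)/C=C/CO[Si](c2ccccc2)(c2ccccc2)C(C)(C)C)ccc1OC(C)=O | intermediate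
12 | 4-[(2S,3R,4S)-4-[3,4-bis(4-methylbenzenesulfonyloxy)benzoyl]-3-({[tert-butyl(diphenyl)silyl]oxy}methyl)oxolan-2-yl]-2-methoxyphenyl acetate | COc1cc([C@H]2OC[C@@H](C(=O)c3ccc(OS(=O)(=O)c4ccc(C)cc4)c(OS(=O)(=O)c4ccc(C)cc4)c3)[C@@H]2CO[Si](c2ccccc2)(c2ccccc2)C(C)(C)C)ccc1OC(C)=O | intermediate
13 | 4-[(2S,3R,4S)-4-{(R)-[3,4-bis(4-methylbenzenesulfonyloxy)phenyl](hydroxy)methyl}-3-({[tert-butyl(diphenyl)silyl]oxy}methyl)oxolan-2-yl]-2-methoxyphenyl acetate | COc1cc([C@H]2OC[C@@H]([C@@H](O)c3ccc(OS(=O)(=O)c4ccc(C)cc4)c(OS(=O)(=O)c4ccc(C)cc4)c3)[C@@H]2CO[Si](c2ccccc2)(c2ccccc2)C(C)(C)C)ccc1OC(C)=O | intermediate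
14 | 4-[(R)-{(3S,4R,5S)-4-({[tert-butyl(diphenyl)silyl]oxy}methyl)-5-(4-hydroxy-3-methoxyphenyl)oxolan-3-yl}(hydroxy)methyl]benzene-1,2-diol | COc1cc([C@H]2OC[C@@H]([C@@H](O)c3ccc(O)c(O)c3)[C@@H]2CO[Si](c2ccccc2)(c2ccccc2)C(C)(C)C)ccc1O | intermediate
15 | 4-[(R)-hydroxy{(3S,4R,5S)-5-(4-hydroxy-3-methoxyphenyl)-4-(hydroxymethyl)oxolan-3-yl}methyl]benzene-1,2-diol | COc1cc([C@H]2OC[C@@H]([C@@H](O)c3ccc(O)c(O)c3)[C@@H]2CO)ccc1O | target

Total step count: 9. Longest linear sequence: 9 steps (1 to 15); 3, 6 and 9 enter as commercial reagents.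

Steps most likely to fail: 6, 3 and 4.

Step 6. The stereochemical information of C7' could be lost before or during C–C bond formation, either by reversible ionisation of the tertiary benzylic C–O bond or by reaction through the alternative chair with the aryl group axial. The ketone would then be formed with lowered enantiomeric purity. The fallback sets out from 12 and returns at 13. Absolute control is moved to the reduction, which would be run as a kinetic resolution with the step 7 catalyst and a deficit of BH3·SMe2 at −40 °C. The matched ketone 12 should be reduced to 13, while its mismatched enantiomer, 4-[(2R,3S,4R)-4-[3,4-bis(4-methylbenzenesulfonyloxy)benzoyl]-3-({[tert-butyl(diphenyl)silyl]oxy}methyl)oxolan-2-yl]-2-methoxyphenyl acetate F1, should stay behind as ketone and be removed by chromatography.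

Step 3. Facial discrimination of this electron-poor aryl glyoxylate could be poor, or uncatalysed background addition at 70 °C could erode the selectivity. The fallback sets out from 5 and 6 and returns at 8. The lithium acetylide of 6 (n-BuLi, THF, −78 °C) would be added to 5 to give racemic ethyl 2-[3,4-bis(4-methylbenzenesulfonyloxy)phenyl]-5-{[tert-butyl(diphenyl)silyl]oxy}-2-hydroxypent-3-ynoate F2. Reduction as in step 4 would give the racemic (3E)-2-[3,4-bis(4-methylbenzenesulfonyloxy)phenyl]-5-{[tert-butyl(diphenyl)silyl]oxy}pent-3-ene-1,2-diol F3. F3 would be resolved by lipase-catalysed acylation of the primary hydroxyl (Burkholderia cepacia lipase or an enantiocomplementary lipase, vinyl acetate, tert-butyl methyl ether). The enzyme would be chosen so that the (S)-diol is converted into (2S,3E)-2-[3,4-bis(4-methylbenzenesulfonyloxy)phenyl]-5-{[tert-butyl(diphenyl)silyl]oxy}-2-hydroxypent-3-en-1-yl acetate F4 and (R)-diol 8 is recovered unchanged.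

Step 4. Hydride could attack the sulfur of the aryl sulfonates, or the alkenylalanate could lose the silyloxy group by β-elimination to an allene. The fallback sets out from 7 and returns at 8. Only the ester would be reduced with NaBH4 (EtOH, 0 °C; α-hydroxy esters are reduced by borohydride) to (2S)-2-[3,4-bis(4-methylbenzenesulfonyloxy)phenyl]-5-{[tert-butyl(diphenyl)silyl]oxy}pent-3-yne-1,2-diol F5. The propargylic alcohol would then be reduced to the E-alkene by electron transfer with CrSO4 in aqueous DMF at rt, conditions under which aryl sulfonates and silyl ethers are inert.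

Further compounds
F1 | step 6 | 4-[(2R,3S,4R)-4-[3,4-bis(4-methylbenzenesulfonyloxy)benzoyl]-3-({[tert-butyl(diphenyl)silyl]oxy}methyl)oxolan-2-yl]-2-methoxyphenyl acetate | COc1cc([C@@H]2OC[C@H](C(=O)c3ccc(OS(=O)(=O)c4ccc(C)cc4)c(OS(=O)(=O)c4ccc(C)cc4)c3)[C@H]2CO[Si](c2ccccc2)(c2ccccc2)C(C)(C)C)ccc1OC(C)=O
F2 | step 3 | racemic ethyl 2-[3,4-bis(4-methylbenzenesulfonyloxy)phenyl]-5-{[tert-butyl(diphenyl)silyl]oxy}-2-hydroxypent-3-ynoate | CCOC(=O)C(O)(c1ccc(OS(=O)(=O)c2ccc(C)cc2)c(OS(=O)(=O)c2ccc(C)cc2)c1)C#CCO[Si](c1ccccc1)(c1ccccc1)C(C)(C)C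
F3 | step 3 | racemic (3E)-2-[3,4-bis(4-methylbenzenesulfonyloxy)phenyl]-5-{[tert-butyl(diphenyl)silyl]oxy}pent-3-ene-1,2-diol | OCC(O)(c1ccc(OS(=O)(=O)c2ccc(C)cc2)c(OS(=O)(=O)c2ccc(C)cc2)c1)/C=C/CO[Si](c1ccccc1)(c1ccccc1)C(C)(C)C
F4 | step 3 | (2S,3E)-2-[3,4-bis(4-methylbenzenesulfonyloxy)phenyl]-5-{[tert-butyl(diphenyl)silyl]oxy}-2-hydroxypent-3-en-1-yl acetate | CC(=O)OC[C@@](O)(c1ccc(OS(=O)(=O)c2ccc(C)cc2)c(OS(=O)(=O)c2ccc(C)cc2)c1)/C=C/CO[Si](c1ccccc1)(c1ccccc1)C(C)(C)C
F5 | step 4 | (2S)-2-[3,4-bis(4-methylbenzenesulfonyloxy)phenyl]-5-{[tert-butyl(diphenyl)silyl]oxy}pent-3-yne-1,2-diol | OC[C@](O)(c1ccc(OS(=O)(=O)c2ccc(C)cc2)c(OS(=O)(=O)c2ccc(C)cc2)c1)C#CCO[Si](c1ccccc1)(c1ccccc1)C(C)(C)C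
A1 | direct plan | 3-hydroxybutyl (E)-ferulate (one enantiomer; tether stereocentre left unspecified in the SMILES of A1–A3) | COc1cc(/C=C/C(=O)OCCC(C)O)ccc1O
A2 | direct plan | 4-[(E)-feruloyloxy]butan-2-yl (E)-caffeate | COc1cc(/C=C/C(=O)OCCC(C)OC(=O)/C=C/c2ccc(O)c(O)c2)ccc1O
A3 | direct plan | macrocyclic heterodimeric β-truxinate (cyclobutane cis-fused to the nine-membered dilactone) | O=C1OCCC(C)OC(=O)[C@H]2[C@H](c3ccc(O)c(O)c3)[C@H](c3ccc(O)c(OC)c3)[C@@H]12
A4 | direct plan | [(1R,2S,3R,4S)-3-(3,4-dihydroxyphenyl)-4-(4-hydroxy-3-methoxyphenyl)cyclobutane-1,2-diyl]dimethanol | OC[C@@H]1[C@@H](c2ccc(O)c(OC)c2)[C@@H](c2ccc(O)c(O)c2)[C@@H]1CO
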